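Slowness in the earlier runs comes after the starting material. In noon at 0.833 d the starting material reads 2.1% and the target 5.3%, so I take it that material waits as an intermediate, and I ask how that intermediate splits between target and loss.

the same everywhere: starting material 20 mM
- noon: reagent 18 mM (fed, over 3.0 d); catalyst 10 µM; temperature 75 °C; run made earlier; the fed solution adds 0.50 times the starting volume
- winter: reagent 27 mM (fed, over 3.0 d); catalyst 10 µM; temperature 86 °C; run made earlier; the fed solution adds 0.50 times the starting volume
- dawn: reagent 36 mM (fed, over 3.0 d); catalyst 5 µM; temperature 75 °C; run made earlier; the fed solution adds 0.50 times the starting volume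
- ochre: reagent 36.0 mM; catalyst 10 µM; temperature 70 °C; everything together at the start, the whole solution of reagent included, so that from the start the volume is larger by 0.50 times the starting volume; time 8.0 d
- blue: reagent 36.0 mM (fed, over 3.0 d); catalyst 10 µM; temperature 90 °C; the fed solution adds 0.50 times the starting volume; time 8.0 d

| run | time / d | target / % | starting material / % |
|---|---|---|---|
| noon | 0.833 | 5.3 | 2.1 |
| noon | 2.50 | 30.3 | 0 |
| noon | 5.00 | 52.9 | 0.3 |
| noon | 8.00 | 60.2 | 0.1 |
| noon | 10.0 | 64.0 | 0 |
| noon | 12.0 | 65.3 | 0.8 |
| winter | 0.417 | 5.2 | 2.9 |
| winter | 1.25 | 23.4 | 0.3 |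
| winter | 2.50 | 46.3 | 0 |
| winter | 4.00 | 56.9 | 0 |
| winter | 5.00 | 59.2 | 0 |
| winter | 6.00 | 59.8 | 0.5 |
| dawn | 1.04 | 8.8 | 9.2 |
| dawn | 2.00 | 25.3 | 1.5 |
| dawn | 4.00 | 50.2 | 0.7 |
| dawn | 6.00 | 62.2 | 0.3 |
| dawn | 12.0 | 69.2 | 0.5 |

(each reading ± 0.5 percentage points)

- charges are per starting volume, the dose included; the dosed solution carries all of it

* which of the two ends with the higher amount of target, in percent of the starting material charged ("neither" if they lie within 2 percentage points) (ochre / blue / neither)
* target at the end, in percent of the starting material charged, ochre
* target at the end, in percent of the starting material charged, blue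

I take the end odds O, target over the rest of the material. My guess is that the target step needs reagent and catalyst while the loss needs neither, so O should grow with the pull, reagent charge times catalyst charge. Dawn's pull is my unit. Noon's pull equals it, and noon's 65.3% lies near dawn's 69.2%.

Dawn, at 75 °C, gives O = 2.25 on one unit. Winter, at 86 °C, ends at 59.8%, so O = 1.49 on 1.50 units, which is 0.992 per unit. Continuing the same fall per degree gives 3.26 at 70 °C. This σ, the end odds per unit of pull at ochre's temperature, a selectivity factor, is what I carry. At 90 °C the same line gives 0.737.

Ochre has dawn's reagent and twice its catalyst, so 2.00 units and O = 6.52, which means 86.7% target once finished. Blue has the same pull, so O = 1.47 and 59.6%.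

The weak link is whether cold ochre finishes. Dawn's gap to its last reading closes at 0.499 d⁻¹. If the cold cancels ochre's extra catalyst, my estimate leaves 1.84% of the gap unfinished after 8.0 d. So I commit to 85.1% for ochre and 59.6% for blue.

The forecast names ochre, with ochre at 72% (66% to 77%) and blue at 59% (54% to 63%), holding that “heat favours a loss path”. My ochre stands higher.

The flask gives ochre 86.3% and blue 58.1%, so ochre leads.

    starting material + intermediate → side product A (k = 0.0390 M⁻¹ min⁻¹, Ea = 70.0 kJ mol⁻¹)
    reagent + catalyst + intermediate → catalyst + target (k = 8400 M⁻² min⁻¹, Ea = 47.0 kJ mol⁻¹)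
    intermediate → side product B (k = 2.30 × 10⁻⁴ min⁻¹, Ea = 112 kJ mol⁻¹)
    starting material + catalyst → catalyst + intermediate (k = 790 M⁻¹ min⁻¹, Ea = 63.0 kJ mol⁻¹)
    (constants at 90 °C)

The loss that σ counts shows in blue: side product B holds 33.5% at 8.00 d, and blue without that step ends at 91.3%, so that step is the main reason blue stays low. Ochre's odds of target over side products A and B are 7.36, against my 6.52.

The neighbouring flask is ochre with catalyst at 0.0040 mM, so σ gives O = 2.61, or 72.3% once finished. Computed, it holds 63.7% target with 13.3% intermediate still standing, and odds of 2.78 on what has finished.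

(The readings are simulated for substances that don't exist; noise was put on by code.)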